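**Plan**

Cuts, in retrosynthetic order: the C1 oxygen (allylic oxidation); the C9–O acyl bond (angelate); the C9–H bond together with the C7–O acyl bond (one hydride/acyl transfer from (E)-2-methylbut-2-enal); the ring bond C7–C8 (aldol); C8–C9 (methyl addition); C5–C6 (olefination); the C9–O bond (C–H oxidation of a C10 methyl group).
Ring order forward: the cyclobutane (C4, C5, C11, C10) and the cyclohexene (C1–C4, C11 and C5 or C10) come together from (−)-verbenone by a photochemical 1,3-shift. The arms are then grown on C10 and C5. The seven-membered ring (C5–C6–C7–C8–C9–C10, closed through C4 or C11) forms last.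
Enabling feature: C5 and C10 lie 1,3 across the folded cyclobutane and hold C6 and C9 on the same side, facing each other, and both C6 and C10 are quaternary. An acetyl group on C10 can therefore enolise only at C8, and a formyl group on C6 can only be the acceptor.
Stereochemistry: C4 and C11 come from verbenone. C10 comes from oxidising the one methyl group that a C5 oxygen can reach. C5 comes from reduction on the side of the C1–C3 bridge. C7 comes from a chiral boron reagent, because the frame around the new ring is nearly mirror-symmetric and cannot choose. C9 follows from C7 by internal hydride delivery (anti). The ester geometries come from the reagents.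

Key step: step 15

Numbering (used for all compounds): C1 is the carbonyl carbon of the target. C2=C3 is the ring alkene, with CH3 on C3. C4 (on C3) and C11 (on C1) are the bridgeheads. C5 is the cyclobutane CH bearing C6 (CMe2). C7 carries the O-tigloyl group, C8 is CH2, and C9 carries the O-angeloyl group. C10 is the quaternary cyclobutane carbon bearing CH3. On C5 and C10, "bridge side" means pointing toward the C1–C3 bridge and "cross side" means pointing toward the opposite cyclobutane carbon. The target is 4R,5S,7R,9R,10R,11R.

Assumption: the sense of induction known for (−)-Ipc2BCl in intermolecular methyl ketone aldol additions (R carbinol when the aldehyde substituent outranks CH2) is taken to hold in the bridged transition state. Since the substrate itself is unbiased, the (+)-reagent would serve if the sense is reversed.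

**Step 1**
Reactants: 1 (1S,5S)-(−)-verbenone
Product: 2 (1R,5S)-chrysanthenone (2,7,7-trimethylbicyclo[3.1.1]hept-2-en-6-one; C5 ketone, C10 gem-dimethyl)
Conditions: hν (medium-pressure Hg lamp, Pyrex), cyclohexane, 20 °C, partial conversion
Reagents that add atoms: none
Why: Known photochemical 1,3-alkyl shift of this enone, in which the CMe2 carbon moves suprafacially from the γ-bridgehead to the enone α-carbon while the bridgehead next to the carbonyl (later C11) is untouched and fixes the absolute configuration, and irradiation is stopped early because reversible opening to an achiral dienyl ketene would erode optical purity.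

**Step 2**
Reactants: 2 (1R,5S)-chrysanthenone
Product: 3 (1R,5S,6R)-2,7,7-trimethylbicyclo[3.1.1]hept-2-en-6-ol (C5–OH on the cross side)
Conditions: LiAlH4, Et2O, −78 → 0 °C
Reagents that add atoms: none
Why: Hydride addition to the strained, non-enolisable cyclobutanone from the bridge side, because the cross side of C5 is screened by the cross-side methyl group of C10, so the hydroxyl ends up next to that methyl group.

**Step 3**
Reactants: 3 cross-side C5 alcohol
Product: 5 cyclic silyl ether (six-membered C5–O–SiEt2–C9H2–C10 ring), via diethylhydrosilyl ether 4 (not isolated)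
Conditions: Et2SiH2, [Ir(cod)OMe]2 (cat.), THF, rt; then [Rh(cod)Cl]2 (cat.), Xantphos, norbornene, THF, 100 °C
Reagents that add atoms: diethylsilane CC[SiH2]CC
Why: Dehydrogenative O-silylation followed by the known rhodium/Xantphos-catalysed intramolecular silylation of a primary C–H bond δ to a silyl ether oxygen, preferred to an alkoxy-radical relay because a cyclobutyloxy radical flanked by allylic C4 would fragment; only the cross-side methyl of C10 is within reach, which sets C10.

**Step 4**
Reactants: 5 cyclic silyl ether
Product: 6 (1R,5S,6R,7S)-7-(hydroxymethyl)-2,7-dimethylbicyclo[3.1.1]hept-2-en-6-ol (C5–OH and C9H2OH both on the cross side)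
Conditions: H2O2 (30 % aq.), KHCO3, THF/MeOH, 50 °C
Reagents that add atoms: hydrogen peroxide OO
Why: Tamao–Fleming oxidation converts C9–Si into C9–OH with retention of the carbon framework, basic peroxide leaves the trisubstituted alkene alone, and the diol offers a first chance to raise optical purity by recrystallisation.

**Step 5**
Reactants: 6 diol
Product: 7 C9 tert-butyldimethylsilyl ether of 6 (C5–OH free)
Conditions: TBSCl, imidazole, CH2Cl2, 0 °C
Reagents that add atoms: tert-butyldimethylsilyl chloride CC(C)(C)[Si](C)(C)Cl
Why: Sterically controlled silylation, in which the primary C9 hydroxyl reacts well before the secondary cyclobutanol.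

**Step 6**
Reactants: 7 mono-silyl ether
Product: 8 C5 ketone with cross-side C10–CH2OTBS
Conditions: Dess–Martin periodinane, CH2Cl2, 0 °C → rt
Reagents that add atoms: none
Why: Dess–Martin oxidation, a two-electron oxidant chosen because one-electron oxidants cleave cyclobutanols.

**Step 7**
Reactants: 8 C5 ketone; 9 trimethyl 2-phosphonopropionate
Product: 10 methyl 2-(C5-ylidene)propanoate (C5=C6(CH3)CO2CH3 on the core of 8, E/Z mixture)
Conditions: NaH, THF, 0 → 65 °C
Reagents that add atoms: none
Why: Horner–Wadsworth–Emmons olefination of a strained ketone that cannot enolise, with the anion approaching from the bridge side, and with the alkene geometry irrelevant because both isomers converge in steps 8 and 9.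

**Step 8**
Reactants: 10 alkylidene ester
Product: 11 methyl 2-(C5-yl)propanoate (C5–H on the bridge side, C6 on the cross side cis to C9, C6 epimers)
Conditions: Mg, MeOH, 0 °C → rt
Reagents that add atoms: none
Why: Electron-transfer conjugate reduction of an α,β-unsaturated ester, which spares the isolated C2=C3 bond; C5 is protonated from the bridge side because the cross side is blocked by C10–CH2OTBS (the same sense as addition to pinenes anti to the substituted bridge), which sets C5.

**Step 9**
Reactants: 11 ester (C6 epimers)
Product: 12 methyl 2-methyl-2-(C5-yl)propanoate (C6 gem-dimethyl, arm cis to C10–CH2OTBS)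
Conditions: LiN(iPr)2, THF, −78 °C; MeI, −78 → 0 °C
Reagents that add atoms: iodomethane CI
Why: Ester enolate alkylation with the smallest electrophile, which erases the C6 stereocentre and makes C6 quaternary.

**Step 10**
Reactants: 12 silyl ether ester
Product: 13 hydroxy ester (C9H2OH free)
Conditions: Bu4NF, AcOH, THF, rt
Reagents that add atoms: none
Why: Fluoride desilylation, buffered with acetic acid so that no free alkoxide attacks the facing C7 ester.

**Step 11**
Reactants: 13 hydroxy ester
Product: 14 aldehyde ester (C9 formyl on C10)
Conditions: Dess–Martin periodinane, CH2Cl2, rt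
Reagents that add atoms: none
Why: Dess–Martin oxidation of a neopentyl primary alcohol to an aldehyde that cannot enolise.

**Step 12**
Reactants: 14 aldehyde ester
Product: 15 C9 secondary alcohol (1-hydroxyethyl on C10, C9 epimers)
Conditions: MeMgBr, Et2O, −78 °C
Reagents that add atoms: methylmagnesium bromide C[Mg]Br
Why: Grignard addition to the aldehyde is far faster than to the α-quaternary ester at low temperature; the C9 epimers are both used because step 14 erases the centre, and closure of the alkoxide onto the ester would be harmless since step 13 reduces either form to 16.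

**Step 13**
Reactants: 15 hydroxy ester
Product: 16 diol (C7H2OH on C6, C9H(OH)CH3 on C10)
Conditions: LiAlH4, THF, 0 °C → rt
Reagents that add atoms: none
Why: Standard LiAlH4 reduction of a hindered ester, with no other reducible group present.

**Step 14**
Reactants: 16 diol
Product: 17 keto aldehyde (C10 acetyl and C5 2-methyl-1-oxopropan-2-yl, cis on the cyclobutane)
Conditions: (COCl)2, DMSO, CH2Cl2, −78 °C; Et3N, −78 → 0 °C
Reagents that add atoms: none
Why: Swern oxidation activates both hydroxyls before base is added, which avoids hemiacetal formation between the facing arms and over-oxidation to a lactone.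

**Step 15**
Reactants: 17 keto aldehyde
Product: 20 (7R)-7-hydroxylongipin-2-en-9-one, via enol diisopinocampheylborinate 18 (not isolated), via boron aldolate 19 (not isolated)
Conditions: (−)-Ipc2BCl, Et3N, Et2O (0.01 M), −78 → −20 °C; then H2O2, MeOH, pH 7 buffer, 0 °C
Reagents that add atoms: none
Why: Proposed new method: (−)-Ipc2BCl and Et3N turn the acetyl group into enol borinate 18, boron then binds the C7 aldehyde oxygen and C8 adds to C7 through a closed six-membered array of B, O, C9, C8, C7 and O to give aldolate 19, which peroxide releases as 20; the closest known reactions are the intermolecular Ipc2BCl aldol additions of methyl ketones to aldehydes and the base-induced cyclisations of keto aldehydes to hydroxycycloheptanones, and their union in one bridged transition state is what is new. The seven-membered ring (C5, C6, C7, C8, C9, C10 and C4 or C11) closes in the 7-(enolendo)-exo-trig mode, because the enolate bond C8=C9 ends up inside the new ring and the C7 oxygen outside it, a mode that is allowed at this ring size. Closure is favoured because C6 and C9 stand cis on the folded cyclobutane and the C6 gem-dimethyl group presses the formyl group toward C8. The one new stereocentre, C7, cannot be left to the frame, since the surroundings of the forming ring are almost mirror-symmetric about the plane through C2, C5 and C10 (only the distant C1H2 and C3–CH3 differ), so the isopinocampheyl ligands choose the aldehyde face and should give 7R. Regio- and chemoselectivity are secured by the substrate, as C6 and C10 are quaternary and C8 is thus the only enolisable carbon and C7 the only acceptor, while dilution suppresses intermolecular addition. The boron chelate makes the addition irreversible, which prevents the retro-aldol scrambling of C7 open to a lithium aldolate, and the low temperature holds back hydride transfer from an isopinocampheyl group to the aldehyde.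

**Step 16**
Reactants: 20 (7R)-7-hydroxylongipin-2-en-9-one; 21 (E)-2-methylbut-2-enal
Product: 23 (7R,9R)-9-hydroxylongipin-2-en-7-yl tiglate, via hemiacetal 22 (not isolated)
Conditions: 21 (6 equiv), SmI2 (0.3 equiv, premixed with 21), THF, −10 °C, dark
Reagents that add atoms: none
Why: Proposed new method: the trivalent samarium alkoxide formed from SmI2 and 21 joins the C7 alkoxide and 21 as hemiacetal 22, whose C–H bond lies over the C9 carbonyl on the C7–O face and is passed on as hydride through a six-membered array (C9, C8, C7, O, acetal C, H), so that C9–OH appears trans to C7–O (anti, 9R) and the acetal carbon becomes the tigloyl carbonyl with its E double bond untouched; the closest known reaction is the SmI2-catalysed Evans–Tishchenko reduction of acyclic β-hydroxy ketones with saturated or aromatic aldehydes, new here are the enal as hydride donor and a substrate with carbinol and ketone in one seven-membered ring, and directed triacetoxyborohydride reductions of cyclic β-hydroxy ketones show that such bridged delivery is geometrically attainable.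

**Step 17**
Reactants: 23 hydroxy tiglate; 24 angelic acid
Product: 26 (7R,9R)-9-angeloyloxy-7-tigloyloxylongipin-2-ene, via mixed anhydride 25 (not isolated)
Conditions: 24, 2,4,6-Cl3C6H2COCl, Et3N, toluene, rt; then 23, 80 °C
Reagents that add atoms: none
Why: Yamaguchi-type mixed-anhydride esterification without a nucleophilic catalyst, the usual way to angelates because pyridine-type catalysts isomerise Z to E by conjugate addition; the alcohol attacks the less hindered angeloyl carbonyl, and the C7 tiglate cannot migrate because trans-1,3 oxygens on this ring cannot share an orthoester.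

**Step 18**
Reactants: 26 diester
Product: 27 target, (4R,5S,7R,9R,10R,11R)-9-angeloyloxy-7-tigloyloxylongipin-2-en-1-one
Conditions: CrO3, 3,5-dimethylpyrazole, CH2Cl2, −20 °C
Reagents that add atoms: chromium trioxide O=[Cr](=O)=O
Why: Allylic oxidation of the pinene-to-verbenone type, in which C1H2 is the only secondary allylic position of the electron-rich C2=C3 bond (C4–H is a bridgehead), the electron-poor ester double bonds are not attacked, and placing the step last means no free hydroxyl is exposed to the oxidant.

**Compound list**

1 | (1S,5S)-(−)-verbenone | CC1=CC(=O)[C@H]2C[C@@H]1C2(C)C | starting material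
2 | (1R,5S)-chrysanthenone | CC1=CC[C@@H]2C(=O)[C@H]1C2(C)C | intermediate
3 | (1R,5S,6R)-2,7,7-trimethylbicyclo[3.1.1]hept-2-en-6-ol | CC1=CC[C@@H]2[C@@H](O)[C@H]1C2(C)C | intermediate
4 | diethylhydrosilyl ether of 3 | CC1=CC[C@@H]2[C@@H](O[SiH](CC)CC)[C@H]1C2(C)C | intermediate
5 | cyclic silyl ether (C5–O–SiEt2–C9H2–C10) | CC1=CC[C@@H]2[C@H]3O[Si](CC)(CC)C[C@]2(C)[C@@H]13 | intermediate
6 | (1R,5S,6R,7S)-7-(hydroxymethyl)-2,7-dimethylbicyclo[3.1.1]hept-2-en-6-ol | CC1=CC[C@@H]2[C@@H](O)[C@H]1[C@@]2(C)CO | intermediate
7 | C9 TBS ether of 6 | CC1=CC[C@@H]2[C@@H](O)[C@H]1[C@@]2(C)CO[Si](C)(C)C(C)(C)C | intermediate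
8 | C5 ketone with cross-side C10–CH2OTBS | CC1=CC[C@@H]2C(=O)[C@H]1[C@@]2(C)CO[Si](C)(C)C(C)(C)C | intermediate
9 | trimethyl 2-phosphonopropionate | COC(=O)C(C)P(=O)(OC)OC | starting material
10 | C5=C6 alkylidene ester (E/Z mixture) | COC(=O)C(C)=C1[C@H]2CC=C(C)[C@@H]1[C@@]2(C)CO[Si](C)(C)C(C)(C)C | intermediate
11 | saturated ester, C6 arm cis to C9 (C6 epimers) | COC(=O)C(C)[C@@H]1[C@H]2CC=C(C)[C@@H]1[C@@]2(C)CO[Si](C)(C)C(C)(C)C | intermediate
12 | gem-dimethyl ester | COC(=O)C(C)(C)[C@@H]1[C@H]2CC=C(C)[C@@H]1[C@@]2(C)CO[Si](C)(C)C(C)(C)C | intermediate
13 | hydroxy ester | COC(=O)C(C)(C)[C@@H]1[C@H]2CC=C(C)[C@@H]1[C@@]2(C)CO | intermediate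
14 | aldehyde ester | COC(=O)C(C)(C)[C@@H]1[C@H]2CC=C(C)[C@@H]1[C@@]2(C)C=O | intermediate
15 | C9 secondary alcohol ester (C9 epimers) | COC(=O)C(C)(C)[C@@H]1[C@H]2CC=C(C)[C@@H]1[C@@]2(C)C(C)O | intermediate
16 | C7/C9 diol (C9 epimers) | OCC(C)(C)[C@@H]1[C@H]2CC=C(C)[C@@H]1[C@@]2(C)C(C)O | intermediate
17 | keto aldehyde (C10 acetyl, C5 2-methyl-1-oxopropan-2-yl) | CC(=O)[C@@]1(C)[C@@H]2CC=C(C)[C@H]1[C@@H]2C(C)(C)C=O | intermediate
18 | enol diisopinocampheylborinate of 17 | C=C(OB([C@@H]3C[C@@H]4C[C@H]([C@H]3C)C4(C)C)[C@@H]5C[C@@H]6C[C@H]([C@H]5C)C6(C)C)[C@@]1(C)[C@@H]2CC=C(C)[C@H]1[C@@H]2C(C)(C)C=O | intermediate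
19 | C7 diisopinocampheylboron aldolate | O=C1C[C@@H](OB([C@@H]4C[C@@H]5C[C@H]([C@H]4C)C5(C)C)[C@@H]6C[C@@H]7C[C@H]([C@H]6C)C7(C)C)C(C)(C)[C@@H]2[C@H]3CC=C(C)[C@@H]2[C@]31C | intermediate
20 | (7R)-7-hydroxylongipin-2-en-9-one | O=C1C[C@@H](O)C(C)(C)[C@@H]2[C@H]3CC=C(C)[C@@H]2[C@]31C | intermediate
21 | (E)-2-methylbut-2-enal | C/C=C(\C)C=O | starting material
22 | C7 hemiacetal of 20 and 21 (samarium-bound, drawn neutral) | O=C1C[C@@H](OC(O)/C(C)=C/C)C(C)(C)[C@@H]2[C@H]3CC=C(C)[C@@H]2[C@]31C | intermediate
23 | (7R,9R)-9-hydroxylongipin-2-en-7-yl tiglate | O[C@@H]1C[C@@H](OC(=O)/C(C)=C/C)C(C)(C)[C@@H]2[C@H]3CC=C(C)[C@@H]2[C@]31C | intermediate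
24 | angelic acid | C/C=C(/C)C(=O)O | starting material
25 | angelic 2,4,6-trichlorobenzoic anhydride | C/C=C(/C)C(=O)OC(=O)c1c(Cl)cc(Cl)cc1Cl | intermediate
26 | (7R,9R)-9-angeloyloxy-7-tigloyloxylongipin-2-ene | C/C=C(/C)C(=O)O[C@@H]1C[C@@H](OC(=O)/C(C)=C/C)C(C)(C)[C@@H]2[C@H]3CC=C(C)[C@@H]2[C@]31C | intermediate
27 | 9-angeloyloxy-7-tigloyloxylongipin-2-en-1-one (CNP0236543.2) | C/C=C(/C)C(=O)O[C@@H]1C[C@@H](OC(=O)/C(C)=C/C)C(C)(C)[C@@H]2[C@H]3C(=O)C=C(C)[C@@H]2[C@]31C | target

**Totals and risks**

Total step count: 18. Longest linear sequence: 18 steps, from 1. Compounds 9, 21 and 24 each enter directly as purchased.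

Step 16 is the first risk. Hemiacetal formation with the hindered, conjugated enal may be too unfavourable. One samarium centre may be unable to hold both oxygens in the bridged geometry. Retro-aldol opening of the samarium alkoxide may scramble C7. The fallback uses known chemistry, sets out from 20 and returns at 23. The C7 hydroxyl is esterified with tiglic acid (2,4,6-trichlorobenzoyl chloride, Et3N, 4-(dimethylamino)pyridine, toluene, 0 °C) to give the keto tiglate F1. The C9 ketone is then reduced under reagent control by Corey–Bakshi–Shibata reduction. This uses catecholborane and (S)-1-methyl-3,3-diphenyltetrahydropyrrolo[1,2-c][1,3,2]oxazaborole in toluene at −78 °C. With quaternary C10 as the large group and C8H2 as the small group, the 9R alcohol 23 is expected.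

Step 15 is the second risk. The crowded bridged transition state may give poor facial selectivity. Hydride transfer from the borane to the aldehyde may compete with enolisation. Enolisation next to quaternary C10 may also be slow. The fallback uses known chemistry, sets out from 17 and returns at 20. Stereocontrol in the bond-forming event is given up. The lithium enolate (LiN(SiMe3)2, THF, −78 °C) closes the ring to 20 together with the 7S epimer F2. The two are separated by chromatography. F2 is re-equilibrated through retro-aldol opening to 17 and re-closure (substoichiometric LiN(SiMe3)2, THF, 0 °C) and cycled.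

Step 7 is the third risk. Addition of the α-branched phosphonate anion to the flanked ketone may be slow. The alkoxide adduct may also cleave its C4–C5 bond, with loss of an allyl anion, instead of forming the olefin. The fallback sets out from 8 and returns at 12, bypassing 10 and 11. The lithium enolate of methyl isobutyrate (LiN(iPr)2, THF, −78 °C, cold quench) adds from the bridge side to give the tertiary alcohol F3. Methyl chlorooxoacetate and 4-(dimethylamino)pyridine convert it into the methyl oxalate F4. Radical deoxygenation (Bu3SnH, azobisisobutyronitrile, toluene, 110 °C) then lets the planar C5 radical take hydrogen from the bridge side. This swings the arm to the cross side and gives 12.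

**Further compounds**

F1 | step 16 | (7R)-9-oxolongipin-2-en-7-yl tiglate | O=C1C[C@@H](OC(=O)/C(C)=C/C)C(C)(C)[C@@H]2[C@H]3CC=C(C)[C@@H]2[C@]31C
F2 | step 15 | (7S)-7-hydroxylongipin-2-en-9-one | O=C1C[C@H](O)C(C)(C)[C@@H]2[C@H]3CC=C(C)[C@@H]2[C@]31C
F3 | step 7 | C5 tertiary alcohol (OH cross side, C(CH3)2CO2CH3 bridge side) | COC(=O)C(C)(C)[C@@]1(O)[C@H]2CC=C(C)[C@@H]1[C@@]2(C)CO[Si](C)(C)C(C)(C)C
F4 | step 7 | methyl oxalate of F3 | COC(=O)C(C)(C)[C@@]1(OC(=O)C(=O)OC)[C@H]2CC=C(C)[C@@H]1[C@@]2(C)CO[Si](C)(C)C(C)(C)C
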